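**Retrosynthetic overview**

1. The target comes from enol-lactone 19 by saponification; 19 from 18 by cross-metathesis (butenyl → prenyl); 18 from cyclobutanone 16 by removal of a temporary C=O. The acid and the enol OH stay masked together as a six-membered lactone from step 2 to step 14.
2. Key disconnection: the cyclobutane is the [2+2] adduct of the C-prenyl CH=CMe2 bond of dienone 10 with an isopropenylketeniminium ion. The enabling feature is that the ring CH2 lies between the two ring CH atoms and is the only ring carbon without a carbon substituent, so it can carry a temporary carbonyl, while the ring CMe2 is the Markovnikov terminus of a prenyl group already on the quaternary carbon.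
3. The quaternary carbon (C8 of the target chromene; C6 in the pyrano[2,3-f]chromene numbering used for 6–19) is built by two successive O→C Claisen shifts from the 5-oxygen: first achiral (prenyl), then dearomative with chirality transfer from an (R)-but-3-en-2-yl ether.
4. Core: phloroglucinol → Pechmann coumarin → CuH 1,4-reduction (4S) → C8 tigloylation → cinchona-catalysed oxa-Michael closure (cis-dimethylpyranone).
5. Ring order: benzene ring (purchased) → lactone ring (temporary) → pyranone ring → cyclobutane (last).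

Key step: step 10

Assumption: the sense of induction of the CuH ligand (step 2), of quinine (step 4) and of the (2R,5R)-pyrrolidine auxiliary (step 10) is taken as written; if the opposite sense were found, the mirror-image ligand, quinidine or the (2S,5S)-auxiliary would be used with no other change.

**Route**

Step 1
Reactants: 1 phloroglucinol; 2 ethyl 3-oxohexanoate
Product: 3 5,7-dihydroxy-4-propylcoumarin
Conditions: conc. H2SO4, 0 °C → rt
Reagents that add atoms: none
Why: Pechmann condensation (transesterification, ring hydroxyalkylation, dehydration); the threefold symmetry of 1 allows only one regioisomer.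

Step 2
Reactants: 3 5,7-dihydroxy-4-propylcoumarin
Product: 4 (4S)-5,7-dihydroxy-4-propylchroman-2-one
Conditions: Cu(OAc)2·H2O (5 mol %), (R)-DTBM-SEGPHOS (5.5 mol %), (EtO)2MeSiH (5 equiv), t-BuOH (3 equiv), THF, rt; HCl/MeOH work-up
Reagents that add atoms: none
Why: Copper hydride-catalysed asymmetric conjugate reduction of a β,β-disubstituted unsaturated lactone, in which the ligand decides the face of hydride delivery to C4 (4S) and the free phenols should only consume silane until the acidic work-up.

Step 3
Reactants: 4 (4S)-5,7-dihydroxy-4-propylchroman-2-one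
Product: 5 (4S)-5,7-dihydroxy-8-tigloyl-4-propylchroman-2-one
Conditions: tigloyl chloride (1.2 equiv), AlCl3 (3.5 equiv), PhNO2–CH2Cl2, 0 °C → rt; cold 1 M HCl
Reagents that add atoms: tigloyl chloride, C/C=C(\C)C(=O)Cl
Why: Friedel–Crafts acylation at C8 (ortho to 7-OH and para to 5-OH, the site acylated in the parent 5,7-dihydroxy-4-alkylcoumarins), where the aluminium chelate of the ortho-hydroxyaryl enone should keep the enone from closing prematurely.

Step 4
Reactants: 5 (4S)-5,7-dihydroxy-8-tigloyl-4-propylchroman-2-one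
Product: 6 (4S,8R,9S)-tricyclic lactone–pyranone phenol
Conditions: (−)-quinine (20 mol %), chlorobenzene, 15 °C
Reagents that add atoms: none
Why: Cinchona alkaloid-catalysed asymmetric intramolecular oxa-Michael addition of the only phenol ortho to the enone (7-OH), in which the alkaloid ion pair sets C8 (R) and kinetic protonation of the enol places the C9 methyl cis (9S).

Step 5
Reactants: 6 (4S,8R,9S)-tricyclic lactone–pyranone phenol
Product: 7 5-O-(2-methylbut-3-en-2-yl) ether of 6
Conditions: tert-butyl 2-methylbut-3-en-2-yl carbonate (1.5 equiv), Pd(PPh3)4 (2 mol %), THF, 0 °C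
Reagents that add atoms: tert-butyl 2-methylbut-3-en-2-yl carbonate, CC(C)(C)OC(=O)OC(C)(C)C=C
Why: Tsuji–Trost O-allylation, in which the phenoxide of the single free OH attacks the 1,1-dimethylallyl–Pd cation at its more substituted terminus to give the tertiary aryl ether.

Step 6
Reactants: 7 5-O-(2-methylbut-3-en-2-yl) ether of 6
Product: 8 6-prenyl phenol
Conditions: toluene, 110 °C
Reagents that add atoms: none
Why: Aromatic Claisen rearrangement to the only free ortho carbon (C6) with allyl transposition (1,1-dimethylallyl → prenyl), followed by re-aromatisation through tautomerism.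

Step 7
Reactants: 8 6-prenyl phenol
Product: 9 5-O-[(2R)-but-3-en-2-yl] ether of 8
Conditions: (S)-but-3-en-2-ol (1.5 equiv), PPh3, DIAD, toluene, 0 °C → rt
Reagents that add atoms: (S)-but-3-en-2-ol, C[C@H](O)C=C
Why: Mitsunobu etherification, whose SN2 inversion at the carbinol carbon should give the (R)-configured secondary allylic aryl ether.

Step 8
Reactants: 9 5-O-[(2R)-but-3-en-2-yl] ether of 8
Product: 10 (6R)-6-[(E)-but-2-enyl]-6-prenyl dienone
Conditions: chlorobenzene, 130 °C
Reagents that add atoms: none
Why: Dearomative ortho-Claisen rearrangement onto the prenyl-bearing C6 (the other ortho carbon is the ring-fusion C4a), in which the chair transition state with the ether methyl equatorial delivers the allyl terminus to one ring face, so that the (R)-ether centre becomes the (6R)-quaternary centre with an (E)-butenyl group, and the dienone is held by its two vinylogous-ester arrays.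

Step 9
Reactants: 11 3-methylbut-3-enoic acid; 12 (2R,5R)-2,5-dimethylpyrrolidine
Product: 13 1-[(2R,5R)-2,5-dimethylpyrrolidin-1-yl]-3-methylbut-3-en-1-one
Conditions: EDC, HOAt (cat.), CH2Cl2, 0 °C → rt
Reagents that add atoms: none
Why: Carbodiimide amide coupling under base-free conditions, which should keep the β,γ-alkene out of conjugation.

Step 10
Reactants: 10 (6R)-6-[(E)-but-2-enyl]-6-prenyl dienone; 13 1-[(2R,5R)-2,5-dimethylpyrrolidin-1-yl]-3-methylbut-3-en-1-one
Product: 16 cis-2,4-disubstituted 3,3-dimethylcyclobutanone, via keteniminium triflate 14 (not isolated), via cyclobutaniminium triflate 15 (not isolated)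
Conditions: 13 (2.0 equiv), Tf2O (2.1 equiv), 2,4,6-collidine (2.3 equiv), ClCH2CH2Cl, −20 °C → rt; then 10, rt → 60 °C; then H2O (pH 7 phosphate buffer)–CH2Cl2, rt
Reagents that add atoms: water, O
Why: Tf2O/collidine turns amide 13 into the isopropenylketeniminium ion 14, whose electrophilic central carbon is attacked by the CH terminus of the prenyl C=C of 10 (Markovnikov: the positive charge develops on the CMe2 carbon), and the tertiary cation then collapses onto the enamine α-carbon to give cyclobutaniminium 15, which water hydrolyses to ketone 16 with release of the auxiliary. The closest known reaction type is the keteniminium–alkene [2+2] cycloaddition of unactivated olefins, including its auxiliary-controlled variant with C2-symmetric 2,5-dialkylpyrrolidines. The four-membered ring closes in a stepwise, asynchronous intermolecular [2+2] mode (first bond C(=N+)–CH, second bond CMe2–CH(isopropenyl) by 4-exo collapse of the cation–enamine pair). The ring CH that carries the CH2–C6 arm should be set by the C2-symmetric auxiliary, whose methyl groups leave one approach to the cumulene open whichever N-rotamer reacts, while the isopropenyl-bearing CH, being α to the C=N+/C=O group and allylic, is the one readily enolisable centre and should settle in the 2,4-cis arrangement. The step needs chemoselectivity for the trisubstituted prenyl alkene over the 1,2-disubstituted butenyl alkene and the push–pull ring alkenes, secured because only CH=CMe2 offers a tertiary cation, and it needs a core without OH or CO2H, secured by the lactone and pyranone rings that cap all three oxygens of the dienone.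

Step 11
Reactants: 16 cis-2,4-disubstituted 3,3-dimethylcyclobutanone
Product: 17 tosylhydrazone of 16
Conditions: TsNHNH2 (1.3 equiv), EtOH, AcOH (cat.), rt
Reagents that add atoms: p-toluenesulfonyl hydrazide, Cc1ccc(cc1)S(=O)(=O)NN
Why: Hydrazone condensation, expected to be selective for the strained, unconjugated cyclobutanone because the other two carbonyls are deactivated vinylogous esters.

Step 12
Reactants: 17 tosylhydrazone of 16
Product: 18 (6R)-6-butenyl-6-(cyclobutylmethyl) dienone
Conditions: catecholborane (2.5 equiv), CHCl3, 0 °C; then NaOAc·3H2O, 60 °C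
Reagents that add atoms: none
Why: Caglioti-type deoxygenation (hydride reduction of the tosylhydrazone C=N, then loss of sulfinate and N2), which should remove the temporary carbonyl without touching the alkenes or the s-trans-locked conjugated carbonyls and does not involve the ring stereocentres.

Step 13
Reactants: 18 (6R)-6-butenyl-6-(cyclobutylmethyl) dienone
Product: 19 (6R)-6-prenyl-6-(cyclobutylmethyl) dienone lactone
Conditions: 2-methylbut-2-ene (large excess), second-generation Ru–NHC isopropoxybenzylidene metathesis catalyst (5 mol %), CH2Cl2, 40 °C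
Reagents that add atoms: 2-methylbut-2-ene, CC=C(C)C
Why: Olefin cross-metathesis of the 1,2-disubstituted butenyl group, in which the 1,1-disubstituted isopropenyl group on the hindered cyclobutane and the tetrasubstituted ring alkenes should not take part.

Step 14
Reactants: 19 (6R)-6-prenyl-6-(cyclobutylmethyl) dienone lactone
Product: 20 target acid (CNP0364345.1)
Conditions: LiOH·H2O (2.5 equiv), THF–H2O, 0 °C; then 1 M HCl to pH 3
Reagents that add atoms: lithium hydroxide, [Li+].[OH-]
Why: Saponification of the enol lactone (an activated enol ester) should release the acid and the enol OH together, and the delocalised enolate formed on opening resists a second deprotonation, which protects the cis-dimethylpyranone from epimerisation.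

**Compound list**

1 | phloroglucinol | Oc1cc(O)cc(O)c1 | starting material
2 | ethyl 3-oxohexanoate | CCCC(=O)CC(=O)OCC | starting material
3 | 5,7-dihydroxy-4-propyl-2H-chromen-2-one | CCCC1=CC(=O)Oc2cc(O)cc(O)c12 | intermediate
4 | (4S)-5,7-dihydroxy-4-propyl-3,4-dihydro-2H-chromen-2-one | Oc1cc(O)c2[C@@H](CCC)CC(=O)Oc2c1 | intermediate
5 | (4S)-5,7-dihydroxy-8-[(2E)-2-methylbut-2-enoyl]-4-propyl-3,4-dihydro-2H-chromen-2-one | Oc1cc(O)c2[C@@H](CCC)CC(=O)Oc2c1C(=O)/C(C)=C/C | intermediate
6 | (4S,8R,9S)-5-hydroxy-8,9-dimethyl-4-propyl-3,4,8,9-tetrahydro-2H,10H-pyrano[2,3-f]chromene-2,10-dione | c1c(O)c2[C@@H](CCC)CC(=O)Oc2c3C(=O)[C@@H](C)[C@@H](C)Oc13 | intermediate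
7 | (4S,8R,9S)-8,9-dimethyl-5-[(2-methylbut-3-en-2-yl)oxy]-4-propyl-3,4,8,9-tetrahydro-2H,10H-pyrano[2,3-f]chromene-2,10-dione | c1c(OC(C)(C)C=C)c2[C@@H](CCC)CC(=O)Oc2c3C(=O)[C@@H](C)[C@@H](C)Oc13 | intermediate
8 | (4S,8R,9S)-5-hydroxy-8,9-dimethyl-6-(3-methylbut-2-en-1-yl)-4-propyl-3,4,8,9-tetrahydro-2H,10H-pyrano[2,3-f]chromene-2,10-dione | CC(C)=CCc1c(O)c2[C@@H](CCC)CC(=O)Oc2c3C(=O)[C@@H](C)[C@@H](C)Oc13 | intermediate
9 | (4S,8R,9S)-5-{[(2R)-but-3-en-2-yl]oxy}-8,9-dimethyl-6-(3-methylbut-2-en-1-yl)-4-propyl-3,4,8,9-tetrahydro-2H,10H-pyrano[2,3-f]chromene-2,10-dione | CC(C)=CCc1c(O[C@H](C)C=C)c2[C@@H](CCC)CC(=O)Oc2c3C(=O)[C@@H](C)[C@@H](C)Oc13 | intermediate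
10 | (4S,6R,8R,9S)-6-[(2E)-but-2-en-1-yl]-8,9-dimethyl-6-(3-methylbut-2-en-1-yl)-4-propyl-3,4,8,9-tetrahydro-2H-pyrano[2,3-f]chromene-2,5,10(6H)-trione | CC(C)=CC[C@@]2(C/C=C/C)C(=O)C4=C(OC(=O)C[C@@H]4CCC)C3=C2O[C@H](C)[C@H](C)C3=O | intermediate
11 | 3-methylbut-3-enoic acid | C=C(C)CC(=O)O | starting material
12 | (2R,5R)-2,5-dimethylpyrrolidine | C[C@@H]1CC[C@@H](C)N1 | starting material
13 | 1-[(2R,5R)-2,5-dimethylpyrrolidin-1-yl]-3-methylbut-3-en-1-one | C=C(C)CC(=O)N1[C@H](C)CC[C@H]1C | intermediate
14 | (2R,5R)-2,5-dimethyl-1-(3-methylbuta-1,3-dien-1-ylidene)pyrrolidin-1-ium trifluoromethanesulfonate (keteniminium triflate, formed in situ) | C=C(C)C=C=[N+]1[C@H](C)CC[C@H]1C.[O-]S(=O)(=O)C(F)(F)F | intermediate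
15 | N-cyclobutylidene-(2R,5R)-2,5-dimethylpyrrolidinium trifluoromethanesulfonate corresponding to ketone 16 (cyclobutaniminium triflate, formed in situ; drawn as the cis epimer) | C=C(C)[C@H]1C(=[N+]5[C@H](C)CC[C@H]5C)[C@@H](C[C@@]2(C/C=C/C)C(=O)C4=C(OC(=O)C[C@@H]4CCC)C3=C2O[C@H](C)[C@H](C)C3=O)C1(C)C.[O-]S(=O)(=O)C(F)(F)F | intermediate
16 | (4S,6R,8R,9S)-6-[(2E)-but-2-en-1-yl]-6-{[(1S,3R)-2,2-dimethyl-4-oxo-3-(prop-1-en-2-yl)cyclobutyl]methyl}-8,9-dimethyl-4-propyl-3,4,8,9-tetrahydro-2H-pyrano[2,3-f]chromene-2,5,10(6H)-trione | C=C(C)[C@H]1C(=O)[C@@H](C[C@@]2(C/C=C/C)C(=O)C4=C(OC(=O)C[C@@H]4CCC)C3=C2O[C@H](C)[C@H](C)C3=O)C1(C)C | intermediate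
17 | 4-methylbenzenesulfonohydrazone (tosylhydrazone) of 16 at the cyclobutanone carbonyl | C=C(C)[C@H]1C(=NNS(=O)(=O)c5ccc(C)cc5)[C@@H](C[C@@]2(C/C=C/C)C(=O)C4=C(OC(=O)C[C@@H]4CCC)C3=C2O[C@H](C)[C@H](C)C3=O)C1(C)C | intermediate
18 | (4S,6R,8R,9S)-6-[(2E)-but-2-en-1-yl]-6-{[(1S,3R)-2,2-dimethyl-3-(prop-1-en-2-yl)cyclobutyl]methyl}-8,9-dimethyl-4-propyl-3,4,8,9-tetrahydro-2H-pyrano[2,3-f]chromene-2,5,10(6H)-trione | C=C(C)[C@H]1C[C@@H](C[C@@]2(C/C=C/C)C(=O)C4=C(OC(=O)C[C@@H]4CCC)C3=C2O[C@H](C)[C@H](C)C3=O)C1(C)C | intermediate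
19 | (4S,6R,8R,9S)-6-{[(1S,3R)-2,2-dimethyl-3-(prop-1-en-2-yl)cyclobutyl]methyl}-8,9-dimethyl-6-(3-methylbut-2-en-1-yl)-4-propyl-3,4,8,9-tetrahydro-2H-pyrano[2,3-f]chromene-2,5,10(6H)-trione | C=C(C)[C@H]1C[C@@H](C[C@@]2(CC=C(C)C)C(=O)C4=C(OC(=O)C[C@@H]4CCC)C3=C2O[C@H](C)[C@H](C)C3=O)C1(C)C | intermediate
20 | (3S)-3-[(2R,3S,8R)-8-{[(1S,3R)-2,2-dimethyl-3-(prop-1-en-2-yl)cyclobutyl]methyl}-5-hydroxy-2,3-dimethyl-8-(3-methylbut-2-en-1-yl)-4,7-dioxo-3,4,7,8-tetrahydro-2H-chromen-6-yl]hexanoic acid | C=C(C)[C@H]1C[C@@H](C[C@@]2(CC=C(C)C)C(=O)C([C@@H](CCC)CC(=O)O)=C(O)C3=C2O[C@H](C)[C@H](C)C3=O)C1(C)C | target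

**Step count and risks**

Total step count: 14. Longest linear sequence: 13 (steps 1–8 and 10–14; step 9 is a one-step side branch).

Steps most likely to fail:

1. Step 10. The keteniminium ion may be consumed by self-condensation or electrocyclisation before it meets the hindered alkene, or be captured by the butenyl alkene. The auxiliary may also discriminate poorly between the two faces of an acyclic alkene, and enolisation at both α-carbons would erase what discrimination there is. Fallback: setting out from 10, the cycloaddition would be run under the same Tf2O/collidine conditions with the dioxolane-masked acetoacetamide 1-[(2R,5R)-2,5-dimethylpyrrolidin-1-yl]-2-(2-methyl-1,3-dioxolan-2-yl)ethan-1-one F1 (from 12 and commercial 2-(2-methyl-1,3-dioxolan-2-yl)acetic acid), a saturated α-alkyl keteniminium precursor, to give the ketal cyclobutanone F2. Its tosylhydrazone F3 would be reduced with catecholborane to the ketal cyclobutane F4, PPTS in wet acetone would unmask the methyl ketone F5 (whose α-carbon should settle cis), and base-free methylenation (Zn, CH2Br2, TiCl4) of this only unconjugated ketone would come back to the route at 18. The isopropenyl group is then built after the ring instead of arriving with it.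

2. Step 8. Chirality transfer may leak through the boat transition state or through ionisation–recombination of the secondary allylic ether, and further [3,3] shifts may carry an allyl group to a ring-fusion carbon. Fallback: setting out from phenol 8, the (E)-but-2-en-1-yl carbonate F6 would be made ((E)-but-2-en-1-yl chloroformate, pyridine) and submitted to a Pd-catalysed decarboxylative asymmetric allylic dearomatisation (Pd2(dba)3, C2-symmetric diaminocyclohexane-derived diphosphine, dioxane, rt). Reversible O-allylation should funnel the linear butenyl group to C6, with the face chosen by the ligand instead of by a stereocentre in the substrate; this comes back to the route at 10.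

3. Step 11 (with step 12). The hydrazide may be acylated by the enol lactone, ene-hydrazine tautomerism may epimerise both α-carbons, or condensation may occur at another carbonyl. Fallback: setting out from 16, NaBH4 (MeOH–THF, −78 °C) would reduce only the strained ketone to the all-cis cyclobutanol F7. Its O-phenyl thionocarbonate F8 (PhOC(S)Cl, pyridine, DMAP) would undergo Barton–McCombie deoxygenation (Bu3SnH in high concentration to outrun ring opening of the cyclobutyl radical, AIBN, toluene, 80 °C) and come back to the route at 18.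

Further compounds
F1 | step 10 | 1-[(2R,5R)-2,5-dimethylpyrrolidin-1-yl]-2-(2-methyl-1,3-dioxolan-2-yl)ethan-1-one | CC1(CC(=O)N2[C@H](C)CC[C@H]2C)OCCO1
F2 | step 10 | ketal cyclobutanone: analogue of 16 with 2-methyl-1,3-dioxolan-2-yl in place of prop-1-en-2-yl | CC5(OCCO5)[C@H]1C(=O)[C@@H](C[C@@]2(C/C=C/C)C(=O)C4=C(OC(=O)C[C@@H]4CCC)C3=C2O[C@H](C)[C@H](C)C3=O)C1(C)C
F3 | step 10 | tosylhydrazone of F2 | CC5(OCCO5)[C@H]1C(=NNS(=O)(=O)c6ccc(C)cc6)[C@@H](C[C@@]2(C/C=C/C)C(=O)C4=C(OC(=O)C[C@@H]4CCC)C3=C2O[C@H](C)[C@H](C)C3=O)C1(C)C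
F4 | step 10 | ketal cyclobutane: analogue of 18 with 2-methyl-1,3-dioxolan-2-yl in place of prop-1-en-2-yl | CC5(OCCO5)[C@H]1C[C@@H](C[C@@]2(C/C=C/C)C(=O)C4=C(OC(=O)C[C@@H]4CCC)C3=C2O[C@H](C)[C@H](C)C3=O)C1(C)C
F5 | step 10 | methyl ketone: analogue of 18 with acetyl in place of prop-1-en-2-yl | CC(=O)[C@H]1C[C@@H](C[C@@]2(C/C=C/C)C(=O)C4=C(OC(=O)C[C@@H]4CCC)C3=C2O[C@H](C)[C@H](C)C3=O)C1(C)C
F6 | step 8 | (2E)-but-2-en-1-yl carbonate of phenol 8 | CC(C)=CCc1c(OC(=O)OC/C=C/C)c2[C@@H](CCC)CC(=O)Oc2c3C(=O)[C@@H](C)[C@@H](C)Oc13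
F7 | step 11 | all-cis cyclobutanol from reduction of 16 | C=C(C)[C@H]1[C@@H](O)[C@@H](C[C@@]2(C/C=C/C)C(=O)C4=C(OC(=O)C[C@@H]4CCC)C3=C2O[C@H](C)[C@H](C)C3=O)C1(C)C
F8 | step 11 | O-phenyl thionocarbonate of F7 | C=C(C)[C@H]1[C@@H](OC(=S)Oc6ccccc6)[C@@H](C[C@@]2(C/C=C/C)C(=O)C4=C(OC(=O)C[C@@H]4CCC)C3=C2O[C@H](C)[C@H](C)C3=O)C1(C)C
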